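**Retrosynthetic overview**

1. The last C=C bond (C5′=C11) is made by a Knoevenagel union of the 1,5-dihydro "fragirubrin-type" core 19 (C5′H2 nucleophile) with the mitorubrinal-type enal 34. The orsellinate is attached before the union, the hydroxy-fatty ester after it, and global desilylation ends the route.
2. Each carbocycle is opened at C8–C8a: a light-driven dienol (vinylogous Dieckmann) closure of a pyranylidene ketone onto a lactic-acid dioxolanone, which also frees the C7 carbinol.
3. C7 and C7′ come from (R)- and (S)-lactic acid through Seebach aldols of their pivalaldehyde acetals with (pyran-4-ylidene)acetaldehydes. C10′ comes from (S)-propylene oxide and C13″ from (S)-epichlorohydrin.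
4. Ring order in both halves: dihydropyranone first (alkyne + β-propiolactone), carbocycle second (photocyclisation). The mitorubrin half is then dehydrogenated to the azaphilone.

Assumption: (R)-lactic acid, (S)-propylene oxide and (S)-epichlorohydrin are taken as inexpensive commercial chiral materials alongside (S)-lactic acid, and the C5′=C11 geometry of the target is taken to be the thermodynamically preferred one.

Isochromene numbering is used; primes mark the fragirubrin half. TBS = tert-butyldimethylsilyl.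

**Route**

Step 1
Reactants: 1 (S)-lactic acid; 2 pivalaldehyde
Product: 3 (2S,5S)-2-tert-butyl-5-methyl-1,3-dioxolan-4-one
Conditions: p-TsOH·H2O (cat.), H2SO4 (cat.), pentane, reflux (Dean–Stark); recrystallised at −78 °C
Reagents that add atoms: pivalaldehyde (2), CC(C)(C)C=O
Why: Acid-catalysed acetalisation (Seebach self-regeneration of stereocentres); the lactic acid centre steers the new acetal carbon cis (about 4:1, raised to >98:2 by crystallisation).

Step 2
Reactants: 4 (R)-lactic acid; 2 pivalaldehyde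
Product: 5 (2R,5R)-2-tert-butyl-5-methyl-1,3-dioxolan-4-one
Conditions: p-TsOH·H2O (cat.), H2SO4 (cat.), pentane, reflux (Dean–Stark); recrystallised at −78 °C
Reagents that add atoms: pivalaldehyde (2), CC(C)(C)C=O
Why: Same acetalisation in the mirror-image series; the acetal centre is again set cis by the lactic acid centre.

Step 3
Reactants: 6 (S)-propylene oxide; 7 lithium acetylide–ethylenediamine complex
Product: 8 (S)-pent-4-yn-2-ol
Conditions: DMSO, 0 °C → rt; aqueous work-up
Reagents that add atoms: lithium acetylide–ethylenediamine complex (7), [Li+].[C-]#C.NCCN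
Why: SN2 opening of the epoxide at the unsubstituted carbon, which leaves the bought stereocentre untouched.

Step 4
Reactants: 8 (S)-pent-4-yn-2-ol; 9 tert-butyldimethylsilyl chloride
Product: 10 (S)-tert-butyldimethyl(pent-4-yn-2-yloxy)silane
Conditions: imidazole, DMF, rt
Reagents that add atoms: TBSCl (9), CC(C)(C)[Si](C)(C)Cl
Why: Standard silylation of the secondary alcohol, needed for the organolithium steps that follow.

Step 5
Reactants: 10 (S)-tert-butyldimethyl(pent-4-yn-2-yloxy)silane; 11 β-propiolactone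
Product: 13 (S)-6-[2-(tert-butyldimethylsilyloxy)propyl]-2,3-dihydro-4H-pyran-4-one, via hydroxy ynone 12 (not isolated)
Conditions: n-BuLi, THF, −78 °C; cannulated into 11 (1.5 equiv), −78 °C; AcOH; then AgOTf (5 mol%), CH2Cl2, rt
Reagents that add atoms: β-propiolactone (11), O=C1CCO1
Why: Acyl substitution of the strained lactone by the lithium acetylide gives the β-hydroxy ynone, which closes by silver-catalysed 6-endo-dig oxa-Michael addition to the dihydropyranone (pyran ring formed; no stereocentre touched).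

Step 6
Reactants: 13 (S)-6-[2-(tert-butyldimethylsilyloxy)propyl]-2,3-dihydro-4H-pyran-4-one; 14 (Z)-1-bromo-2-ethoxyethene
Product: 16 (E)-2-{6-[(S)-2-(tert-butyldimethylsilyloxy)propyl]-2,3-dihydro-4H-pyran-4-ylidene}acetaldehyde, via carbinol adduct 15 (not isolated)
Conditions: 14, n-BuLi, THF, −78 °C; then 13, −78 °C; 0.5 M HCl, THF, 0 °C
Reagents that add atoms: (Z)-1-bromo-2-ethoxyethene (14), CCO/C=C\Br; water, O
Why: 1,2-Addition of (Z)-2-ethoxyvinyllithium to the vinylogous-ester carbonyl followed by acid-triggered allylic transposition with loss of ethanol (Wollenberg formyl olefination) gives the push–pull dienal, expected in the extended form with the formyl group syn to the ring CH2.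

Step 7
Reactants: 3 (2S,5S)-2-tert-butyl-5-methyl-1,3-dioxolan-4-one; 16 (E)-2-{6-[(S)-2-(tert-butyldimethylsilyloxy)propyl]-2,3-dihydro-4H-pyran-4-ylidene}acetaldehyde
Product: 18 (2S,5R)-2-tert-butyl-5-methyl-5-{(E)-2-[6-((S)-2-(tert-butyldimethylsilyloxy)propyl)-2,3-dihydro-4H-pyran-4-ylidene]acetyl}-1,3-dioxolan-4-one, via aldol adduct 17 (not isolated)
Conditions: LDA, THF, −78 °C; then 16; AcOH, −78 °C; crude, MnO2, CH2Cl2, rt
Reagents that add atoms: none
Why: Seebach aldol: the lithium enolate of 3 is attacked anti to the tert-butyl group, so the new chain takes the place of the former H with retention and C5 (the future C7′) becomes R; MnO2 then oxidises the dienylic carbinol (epimer mixture) to the ketone.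

Step 8
Reactants: 18 (2S,5R)-2-tert-butyl-5-methyl-5-{(E)-2-[6-((S)-2-(tert-butyldimethylsilyloxy)propyl)-2,3-dihydro-4H-pyran-4-ylidene]acetyl}-1,3-dioxolan-4-one
Product: 19 (R)-3-[(S)-2-(tert-butyldimethylsilyloxy)propyl]-7-hydroxy-7-methyl-1H-isochromene-6,8(5H,7H)-dione
Conditions: hν (365 nm LEDs), degassed toluene (5 mM), 25 °C
Reagents that add atoms: none
Why: Proposed new method: photochemical vinylogous Dieckmann closure, in which excitation of the cross-conjugated dienone (C6=O syn to the ring CH2) triggers a 1,5-hydrogen shift from C8a to the carbonyl oxygen (photoenolisation) and the resulting (Z)-dienol, its O–H hydrogen-bonded to the neighbouring dioxolanone carbonyl, adds through its terminal carbon C8a to that activated lactone; collapse of the tetrahedral intermediate expels pivalaldehyde, frees the C7′ carbinol and, after tautomerisation, gives the 6,8-dione with C5′H2, while the absence of base protects the α-ketol from retro-Claisen or acyl-shift scrambling so that C7′ (R) is carried through unchanged; the closest known reaction types are photoenolisation/photodeconjugation of enones with γ-hydrogens, trapping of photoenols by carbonyl electrophiles, and the base-mediated vinylogous Dieckmann condensation.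

Step 9
Reactants: 20 (E)-pent-2-en-4-yn-1-ol; 9 tert-butyldimethylsilyl chloride
Product: 21 (E)-tert-butyldimethyl(pent-2-en-4-yn-1-yloxy)silane
Conditions: imidazole, DMF, rt
Reagents that add atoms: TBSCl (9), CC(C)(C)[Si](C)(C)Cl
Why: Standard silylation of the primary allylic alcohol.

Step 10
Reactants: 21 (E)-tert-butyldimethyl(pent-2-en-4-yn-1-yloxy)silane; 11 β-propiolactone
Product: 23 6-[(E)-3-(tert-butyldimethylsilyloxy)prop-1-enyl]-2,3-dihydro-4H-pyran-4-one, via hydroxy ynone 22 (not isolated)
Conditions: n-BuLi, THF, −78 °C; cannulated into 11 (1.5 equiv), −78 °C; AcOH; then AgOTf (5 mol%), CH2Cl2, rt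
Reagents that add atoms: β-propiolactone (11), O=C1CCO1
Why: Same acetylide acylation and silver-catalysed 6-endo-dig oxa-Michael ring closure as in step 5; the (E)-alkene is not touched.

Step 11
Reactants: 23 6-[(E)-3-(tert-butyldimethylsilyloxy)prop-1-enyl]-2,3-dihydro-4H-pyran-4-one; 14 (Z)-1-bromo-2-ethoxyethene
Product: 25 (E)-2-{6-[(E)-3-(tert-butyldimethylsilyloxy)prop-1-enyl]-2,3-dihydro-4H-pyran-4-ylidene}acetaldehyde, via carbinol adduct 24 (not isolated)
Conditions: 14, n-BuLi, THF, −78 °C; then 23, −78 °C; 0.5 M HCl, THF, 0 °C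
Reagents that add atoms: (Z)-1-bromo-2-ethoxyethene (14), CCO/C=C\Br; water, O
Why: Wollenberg formyl olefination as in step 6 (1,2-addition, then acid-triggered transposition with loss of ethanol).

Step 12
Reactants: 5 (2R,5R)-2-tert-butyl-5-methyl-1,3-dioxolan-4-one; 25 (E)-2-{6-[(E)-3-(tert-butyldimethylsilyloxy)prop-1-enyl]-2,3-dihydro-4H-pyran-4-ylidene}acetaldehyde
Product: 27 (2R,5S)-2-tert-butyl-5-methyl-5-{(E)-2-[6-((E)-3-(tert-butyldimethylsilyloxy)prop-1-enyl)-2,3-dihydro-4H-pyran-4-ylidene]acetyl}-1,3-dioxolan-4-one, via aldol adduct 26 (not isolated)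
Conditions: LDA, THF, −78 °C; then 25; AcOH, −78 °C; crude, MnO2, CH2Cl2, rt
Reagents that add atoms: none
Why: Seebach aldol in the mirror-image series: attack anti to the tert-butyl group makes C5 (the future C7) S, and MnO2 oxidises the carbinol to the ketone.

Step 13
Reactants: 27 (2R,5S)-2-tert-butyl-5-methyl-5-{(E)-2-[6-((E)-3-(tert-butyldimethylsilyloxy)prop-1-enyl)-2,3-dihydro-4H-pyran-4-ylidene]acetyl}-1,3-dioxolan-4-one
Product: 29 (S)-7-hydroxy-3-[(E)-3-hydroxyprop-1-enyl]-7-methyl-1H-isochromene-6,8(5H,7H)-dione, via silyl ether 28 (not isolated)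
Conditions: hν (365 nm LEDs), degassed toluene (5 mM), 25 °C; then HF·pyridine, pyridine, THF, 0 °C → rt
Reagents that add atoms: none
Why: Proposed new method: the same photoenolisation (1,5-hydrogen shift from C8a to the C6 carbonyl oxygen) and addition of the dienol terminus to the hydrogen-bond-activated dioxolanone carbonyl as in step 8, with loss of pivalaldehyde and retention of C7 (S), closest known types again being enone photoenolisation, photoenol trapping by carbonyl electrophiles and the anionic vinylogous Dieckmann condensation; buffered fluoride then removes the primary silyl ether.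

Step 14
Reactants: 29 (S)-7-hydroxy-3-[(E)-3-hydroxyprop-1-enyl]-7-methyl-1H-isochromene-6,8(5H,7H)-dione
Product: 30 (S)-7-hydroxy-7-methyl-3-[(E)-3-oxoprop-1-enyl]-6H-isochromene-6,8(7H)-dione
Conditions: DDQ (2.3 equiv), 1,4-dioxane, rt
Reagents that add atoms: none
Why: DDQ dehydrogenation: hydride abstraction at the doubly activated C1 gives a pyrylium ion that loses H-5 to form the azaphilone, and the second equivalent oxidises the allylic alcohol to the enal; C7 is quaternary and unaffected.

Step 15
Reactants: 31 orsellinic acid; 9 tert-butyldimethylsilyl chloride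
Product: 32 tert-butyldimethylsilyl 2,4-bis(tert-butyldimethylsilyloxy)-6-methylbenzoate
Conditions: 9 (3.3 equiv), imidazole, DMF, rt
Reagents that add atoms: TBSCl (9), CC(C)(C)[Si](C)(C)Cl
Why: Exhaustive silylation protects both phenols and gives a silyl ester that can be turned directly into the acid chloride.

Step 16
Reactants: 32 tert-butyldimethylsilyl 2,4-bis(tert-butyldimethylsilyloxy)-6-methylbenzoate; 30 (S)-7-hydroxy-7-methyl-3-[(E)-3-oxoprop-1-enyl]-6H-isochromene-6,8(7H)-dione
Product: 34 (S)-7-methyl-6,8-dioxo-3-[(E)-3-oxoprop-1-enyl]-7,8-dihydro-6H-isochromen-7-yl 2,4-bis(tert-butyldimethylsilyloxy)-6-methylbenzoate, via aroyl chloride 33 (not isolated)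
Conditions: (COCl)2, DMF (cat.), CH2Cl2, 0 °C → rt; high vacuum; then 30, DMAP, i-Pr2NEt, CH2Cl2, rt → 40 °C
Reagents that add atoms: none
Why: Silyl ester to acid chloride under neutral conditions, then DMAP-catalysed acylation of the only free hydroxyl (the tertiary C7–OH), the way 7-O-acyl azaphilones are normally made; no stereocentre is touched.

Step 17
Reactants: 35 (S)-epichlorohydrin; 36 ethylmagnesium bromide
Product: 38 (S)-1,2-epoxypentane, via chlorohydrin 37 (not isolated)
Conditions: CuI (10 mol%), THF, −40 °C; then NaOH (aq), rt; distilled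
Reagents that add atoms: ethylmagnesium bromide (36), CC[Mg]Br
Why: Copper-catalysed Grignard opening at the epoxide CH2 followed by base-induced ring closure of the chlorohydrin; no bond to the stereocentre is broken, so (S) is kept.

Step 18
Reactants: 38 (S)-1,2-epoxypentane; 39 undec-10-ynoic acid
Product: 40 (S)-13-hydroxyhexadec-10-ynoic acid
Conditions: 39, n-BuLi (2.1 equiv), THF–DMPU, −78 → 0 °C; then 38, rt; 1 M HCl work-up
Reagents that add atoms: undec-10-ynoic acid (39), C#CCCCCCCCCC(=O)O
Why: The carboxylate–acetylide dianion opens the epoxide at the terminal carbon (SN2), which assembles the C16 chain with the carbinol centre intact.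

Step 19
Reactants: 40 (S)-13-hydroxyhexadec-10-ynoic acid
Product: 41 (S)-13-hydroxyhexadecanoic acid
Conditions: H2 (1 atm), Pd/C, EtOAc, rt
Reagents that add atoms: none
Why: Catalytic hydrogenation of the alkyne to the saturated chain; the carbinol centre is not affected.

Step 20
Reactants: 41 (S)-13-hydroxyhexadecanoic acid; 9 tert-butyldimethylsilyl chloride
Product: 42 tert-butyldimethylsilyl (S)-13-(tert-butyldimethylsilyloxy)hexadecanoate
Conditions: 9 (2.4 equiv), imidazole, DMF, rt
Reagents that add atoms: TBSCl (9), CC(C)(C)[Si](C)(C)Cl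
Why: Bis-silylation protects the secondary alcohol and gives the silyl ester used for acid chloride formation.

Step 21
Reactants: 19 (R)-3-[(S)-2-(tert-butyldimethylsilyloxy)propyl]-7-hydroxy-7-methyl-1H-isochromene-6,8(5H,7H)-dione; 34 (S)-azaphilone enal bis-TBS orsellinate
Product: 43 7′-hydroxy heterodimer (19 joined at C5′ through an exocyclic (E)-C5′=CH–CH=CH bridge to C3 of 34)
Conditions: i-Pr2NEt (0.3 equiv), AcOH (0.3 equiv), 4 Å MS, CH2Cl2, rt, dark
Reagents that add atoms: none
Why: Knoevenagel condensation of the vinylogous 1,3-diketone C5′H2 with the enal under a tertiary-amine buffer (no primary or secondary amine, which would attack the azaphilone); the trisubstituted alkene equilibrates to the isomer with the chain anti to C6′=O, as in the target, and no sp3 stereocentre is involved.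

Step 22
Reactants: 42 tert-butyldimethylsilyl (S)-13-(tert-butyldimethylsilyloxy)hexadecanoate; 43 7′-hydroxy heterodimer
Product: 45 tetrakis-TBS derivative of the target, via acyl chloride 44 (not isolated)
Conditions: (COCl)2, DMF (cat.), CH2Cl2, 0 °C → rt; evaporated; then 43, DMAP, i-Pr2NEt, CH2Cl2, 0 °C → rt
Reagents that add atoms: none
Why: DMAP-catalysed acylation of the single free hydroxyl (tertiary C7′–OH) by the unhindered aliphatic acid chloride, done after the union so that no enolisable C5′H2 competes.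

Step 23
Reactants: 45 tetrakis-TBS derivative of the target
Product: 46 target
Conditions: HF·pyridine, pyridine, THF, 0 °C → rt
Reagents that add atoms: none
Why: Buffered fluoride cleaves the two aryl and two secondary alkyl silyl ethers without touching the esters, the azaphilone or any stereocentre.

**Compound list**

1 | (S)-lactic acid | C[C@H](O)C(=O)O | starting material
2 | pivalaldehyde | CC(C)(C)C=O | starting material
3 | (2S,5S)-2-tert-butyl-5-methyl-1,3-dioxolan-4-one (cis) | C[C@@H]1O[C@H](C(C)(C)C)OC1=O | intermediate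
4 | (R)-lactic acid | C[C@@H](O)C(=O)O | starting material
5 | (2R,5R)-2-tert-butyl-5-methyl-1,3-dioxolan-4-one (cis) | C[C@H]1O[C@@H](C(C)(C)C)OC1=O | intermediate
6 | (S)-propylene oxide | C[C@H]1CO1 | starting material
7 | lithium acetylide–ethylenediamine complex | [Li+].[C-]#C.NCCN | starting material
8 | (S)-pent-4-yn-2-ol | C#CC[C@H](C)O | intermediate
9 | tert-butyldimethylsilyl chloride (TBSCl) | CC(C)(C)[Si](C)(C)Cl | starting material
10 | (S)-tert-butyldimethyl(pent-4-yn-2-yloxy)silane | C#CC[C@H](C)O[Si](C)(C)C(C)(C)C | intermediate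
11 | β-propiolactone (oxetan-2-one) | O=C1CCO1 | starting material
12 | (S)-7-(tert-butyldimethylsilyloxy)-1-hydroxyoct-4-yn-3-one | OCCC(=O)C#CC[C@H](C)O[Si](C)(C)C(C)(C)C | intermediate
13 | (S)-6-[2-(tert-butyldimethylsilyloxy)propyl]-2,3-dihydro-4H-pyran-4-one | O=C1CCOC(C[C@H](C)O[Si](C)(C)C(C)(C)C)=C1 | intermediate
14 | (Z)-1-bromo-2-ethoxyethene | CCO/C=C\Br | starting material
15 | 6-[(S)-2-(tert-butyldimethylsilyloxy)propyl]-4-[(Z)-2-ethoxyethenyl]-3,4-dihydro-2H-pyran-4-ol (C4 epimers) | CCO/C=C\C1(O)CCOC(C[C@H](C)O[Si](C)(C)C(C)(C)C)=C1 | intermediate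
16 | (E)-2-{6-[(S)-2-(tert-butyldimethylsilyloxy)propyl]-2,3-dihydro-4H-pyran-4-ylidene}acetaldehyde (CHO syn to ring CH2) | O=C/C=C1\CCOC(C[C@H](C)O[Si](C)(C)C(C)(C)C)=C1 | intermediate
17 | (2S,5R)-2-tert-butyl-5-{(E)-1-hydroxy-2-[6-((S)-2-(tert-butyldimethylsilyloxy)propyl)-2,3-dihydro-4H-pyran-4-ylidene]ethyl}-5-methyl-1,3-dioxolan-4-one (carbinol epimers) | C[C@]1(C(O)/C=C2\CCOC(C[C@H](C)O[Si](C)(C)C(C)(C)C)=C2)O[C@H](C(C)(C)C)OC1=O | intermediate
18 | (2S,5R)-2-tert-butyl-5-methyl-5-{(E)-2-[6-((S)-2-(tert-butyldimethylsilyloxy)propyl)-2,3-dihydro-4H-pyran-4-ylidene]acetyl}-1,3-dioxolan-4-one | C[C@]1(C(=O)/C=C2\CCOC(C[C@H](C)O[Si](C)(C)C(C)(C)C)=C2)O[C@H](C(C)(C)C)OC1=O | intermediate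
19 | (R)-3-[(S)-2-(tert-butyldimethylsilyloxy)propyl]-7-hydroxy-7-methyl-1H-isochromene-6,8(5H,7H)-dione | O[C@@]1(C)C(=O)C2=C(C=C(C[C@H](C)O[Si](C)(C)C(C)(C)C)OC2)CC1=O | intermediate
20 | (E)-pent-2-en-4-yn-1-ol | C#C/C=C/CO | starting material
21 | (E)-tert-butyldimethyl(pent-2-en-4-yn-1-yloxy)silane | C#C/C=C/CO[Si](C)(C)C(C)(C)C | intermediate
22 | (E)-8-(tert-butyldimethylsilyloxy)-1-hydroxyoct-6-en-4-yn-3-one | OCCC(=O)C#C/C=C/CO[Si](C)(C)C(C)(C)C | intermediate
23 | 6-[(E)-3-(tert-butyldimethylsilyloxy)prop-1-enyl]-2,3-dihydro-4H-pyran-4-one | O=C1CCOC(/C=C/CO[Si](C)(C)C(C)(C)C)=C1 | intermediate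
24 | 6-[(E)-3-(tert-butyldimethylsilyloxy)prop-1-enyl]-4-[(Z)-2-ethoxyethenyl]-3,4-dihydro-2H-pyran-4-ol (racemic) | CCO/C=C\C1(O)CCOC(/C=C/CO[Si](C)(C)C(C)(C)C)=C1 | intermediate
25 | (E)-2-{6-[(E)-3-(tert-butyldimethylsilyloxy)prop-1-enyl]-2,3-dihydro-4H-pyran-4-ylidene}acetaldehyde (CHO syn to ring CH2) | O=C/C=C1\CCOC(/C=C/CO[Si](C)(C)C(C)(C)C)=C1 | intermediate
26 | (2R,5S)-2-tert-butyl-5-{(E)-1-hydroxy-2-[6-((E)-3-(tert-butyldimethylsilyloxy)prop-1-enyl)-2,3-dihydro-4H-pyran-4-ylidene]ethyl}-5-methyl-1,3-dioxolan-4-one (carbinol epimers) | C[C@@]1(C(O)/C=C2\CCOC(/C=C/CO[Si](C)(C)C(C)(C)C)=C2)O[C@@H](C(C)(C)C)OC1=O | intermediate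
27 | (2R,5S)-2-tert-butyl-5-methyl-5-{(E)-2-[6-((E)-3-(tert-butyldimethylsilyloxy)prop-1-enyl)-2,3-dihydro-4H-pyran-4-ylidene]acetyl}-1,3-dioxolan-4-one | C[C@@]1(C(=O)/C=C2\CCOC(/C=C/CO[Si](C)(C)C(C)(C)C)=C2)O[C@@H](C(C)(C)C)OC1=O | intermediate
28 | (S)-3-[(E)-3-(tert-butyldimethylsilyloxy)prop-1-enyl]-7-hydroxy-7-methyl-1H-isochromene-6,8(5H,7H)-dione | O[C@]1(C)C(=O)C2=C(C=C(/C=C/CO[Si](C)(C)C(C)(C)C)OC2)CC1=O | intermediate
29 | (S)-7-hydroxy-3-[(E)-3-hydroxyprop-1-enyl]-7-methyl-1H-isochromene-6,8(5H,7H)-dione | O[C@]1(C)C(=O)C2=C(C=C(/C=C/CO)OC2)CC1=O | intermediate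
30 | (S)-7-hydroxy-7-methyl-3-[(E)-3-oxoprop-1-enyl]-6H-isochromene-6,8(7H)-dione | O=C/C=C/C1=CC2=CC(=O)[C@](C)(O)C(=O)C2=CO1 | intermediate
31 | orsellinic acid (2,4-dihydroxy-6-methylbenzoic acid) | Cc1cc(O)cc(O)c1C(=O)O | starting material
32 | tert-butyldimethylsilyl 2,4-bis(tert-butyldimethylsilyloxy)-6-methylbenzoate | Cc1cc(O[Si](C)(C)C(C)(C)C)cc(O[Si](C)(C)C(C)(C)C)c1C(=O)O[Si](C)(C)C(C)(C)C | intermediate
33 | 2,4-bis(tert-butyldimethylsilyloxy)-6-methylbenzoyl chloride | Cc1cc(O[Si](C)(C)C(C)(C)C)cc(O[Si](C)(C)C(C)(C)C)c1C(Cl)=O | intermediate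
34 | (S)-7-methyl-6,8-dioxo-3-[(E)-3-oxoprop-1-enyl]-7,8-dihydro-6H-isochromen-7-yl 2,4-bis(tert-butyldimethylsilyloxy)-6-methylbenzoate | O=C/C=C/C1=CC2=CC(=O)[C@](C)(OC(=O)c3c(C)cc(O[Si](C)(C)C(C)(C)C)cc3O[Si](C)(C)C(C)(C)C)C(=O)C2=CO1 | intermediate
35 | (S)-epichlorohydrin | ClC[C@@H]1CO1 | starting material
36 | ethylmagnesium bromide | CC[Mg]Br | starting material
37 | (S)-1-chloropentan-2-ol | CCC[C@H](O)CCl | intermediate
38 | (S)-1,2-epoxypentane | CCC[C@H]1CO1 | intermediate
39 | undec-10-ynoic acid | C#CCCCCCCCCC(=O)O | starting material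
40 | (S)-13-hydroxyhexadec-10-ynoic acid | CCC[C@H](O)CC#CCCCCCCCCC(=O)O | intermediate
41 | (S)-13-hydroxyhexadecanoic acid | CCC[C@H](O)CCCCCCCCCCCC(=O)O | intermediate
42 | tert-butyldimethylsilyl (S)-13-(tert-butyldimethylsilyloxy)hexadecanoate | CCC[C@H](O[Si](C)(C)C(C)(C)C)CCCCCCCCCCCC(=O)O[Si](C)(C)C(C)(C)C | intermediate
43 | 7′-hydroxy heterodimer: (7′R)-7′-hydroxy unit of 19 joined by an exocyclic (E)-C5′=CH–CH=CH bridge (second alkene E) to C3 of the (7S)-azaphilone bis-TBS orsellinate | O[C@@]1(C)C(=O)C2=C(C=C(C[C@H](C)O[Si](C)(C)C(C)(C)C)OC2)/C(=C\C=C\C2=CC3=CC(=O)[C@](C)(OC(=O)c4c(C)cc(O[Si](C)(C)C(C)(C)C)cc4O[Si](C)(C)C(C)(C)C)C(=O)C3=CO2)C1=O | intermediate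
44 | (S)-13-(tert-butyldimethylsilyloxy)hexadecanoyl chloride | CCC[C@H](O[Si](C)(C)C(C)(C)C)CCCCCCCCCCCC(Cl)=O | intermediate
45 | tetrakis-TBS derivative of the target (silyl ethers at both phenols, C10′–O and C13″–O) | CCC[C@H](O[Si](C)(C)C(C)(C)C)CCCCCCCCCCCC(=O)O[C@@]1(C)C(=O)C2=C(C=C(C[C@H](C)O[Si](C)(C)C(C)(C)C)OC2)/C(=C\C=C\C2=CC3=CC(=O)[C@](C)(OC(=O)c4c(C)cc(O[Si](C)(C)C(C)(C)C)cc4O[Si](C)(C)C(C)(C)C)C(=O)C3=CO2)C1=O | intermediate
46 | target | CCC[C@H](O)CCCCCCCCCCCC(=O)O[C@@]1(C)C(=O)C2=C(C=C(C[C@H](C)O)OC2)/C(=C\C=C\C2=CC3=CC(=O)[C@](C)(OC(=O)c4c(C)cc(O)cc4O)C(=O)C3=CO2)C1=O | target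

**Step count and risks**

Total step count: 23. Longest linear sequence: 10 (steps 9, 10, 11, 12, 13, 14, 16, 21, 22, 23, from (E)-pent-2-en-4-yn-1-ol).

The three steps most likely to fail:

Step 8 (and its mirror-image repeat, step 13), the proposed photochemical ring closure. The excited dienone may only isomerise about the exocyclic alkene, the dienol may re-ketonise faster than it attacks the lactone, and in step 13 the side-chain alkene may be partly isomerised. The fallback replaces excited-state enolisation by ground-state anion chemistry. Setting out from 18, γ-deprotonation at the ring CH2 with LiHMDS (2.2 equiv, THF, −78 → −20 °C) gives the extended dienolate, which closes onto the dioxolanone carbonyl in a classical vinylogous Dieckmann condensation with loss of pivalaldehyde. Cold AcOH quench returns the route at 19. In the same way 27 gives 28, which is desilylated as in step 13 to rejoin at 29. This fallback passes through no new compound (none, F0).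

Step 6 (and its repeat, step 11), the formyl olefination of the vinylogous ester. The cation formed on acid treatment of 15 can also be captured by water at the ring carbon C3, which would open the pyran or give the transposed isomer. The fallback avoids any carbocation. Setting out from 13, lithiated N-tert-butyl-2-(trimethylsilyl)acetaldimine (LDA, THF, −78 → 0 °C) adds to the ketone and undergoes Peterson elimination to the unsaturated N-tert-butyl aldimine F1. Buffered hydrolysis (aqueous oxalic acid, 0 °C) returns the route at 16. The same two operations take 23 through the unsaturated N-tert-butyl aldimine F2 to 25.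

Step 21, the Knoevenagel union. A second molecule of 19 can add to the new alkylidene (bis-adduct), the enal can be attacked in conjugate fashion, and the buffer may not bring the C5′=C11 alkene to the desired isomer. The fallback separates C–C bond formation from dehydration. Setting out from 19 and 34, soft enolisation of 19 (MgBr2·OEt2, i-Pr2NEt, CH2Cl2, −20 °C) and addition to 34 stop at the chelated β-hydroxy ketone aldol adduct F3, so no Michael acceptor is present while the bond forms. Mesylation of the secondary carbinol and E1cB elimination (MsCl, Et3N, 0 °C) then return the route at 43, where the alkene can be equilibrated with a trace of acid.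

Further compounds
F0 | step 8 | none | none
F1 | step 6 | (E)-N-tert-butyl-2-{6-[(S)-2-(tert-butyldimethylsilyloxy)propyl]-2,3-dihydro-4H-pyran-4-ylidene}ethan-1-imine | CC(C)(C)/N=C/C=C1\CCOC(C[C@H](C)O[Si](C)(C)C(C)(C)C)=C1
F2 | step 6 | (E)-N-tert-butyl-2-{6-[(E)-3-(tert-butyldimethylsilyloxy)prop-1-enyl]-2,3-dihydro-4H-pyran-4-ylidene}ethan-1-imine | CC(C)(C)/N=C/C=C1\CCOC(/C=C/CO[Si](C)(C)C(C)(C)C)=C1
F3 | step 21 | β-hydroxy ketone aldol adduct of 19 (C5′) and 34 (aldehyde carbon), C5′ and carbinol epimers | O[C@@]1(C)C(=O)C2=C(C=C(C[C@H](C)O[Si](C)(C)C(C)(C)C)OC2)C(C(O)/C=C/C2=CC3=CC(=O)[C@](C)(OC(=O)c4c(C)cc(O[Si](C)(C)C(C)(C)C)cc4O[Si](C)(C)C(C)(C)C)C(=O)C3=CO2)C1=O
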